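In a one-step world the rate falls as substrate goes, yet in the ash run time grows by a factor of 2.24 from the fourth reading to the fifth while target grows by 6.55.

| setting | ash | maple | birch | alder |
|---|---|---|---|---|
| substrate | 0.250 M | 0.100 M | 0.250 M | 0.250 M |
| partner | 0.750 M | 0.600 M | 1.50 M | 0.750 M |
| catalyst | 0.00500 M | 0.00500 M | 0.00500 M | 0.00500 M |
| time |  |  |  | 7.6 min |

| ash run: time / min | ash run: [target] / M | maple run: time / min | maple run: [target] / M | birch run: time / min | birch run: [target] / M |
|---|---|---|---|---|---|
| 0.15 | 0.0017 | 0.15 | 0.0020 | 0.15 | 3 × 10⁻⁴ |
| 0.34 | 0.0013 | 0.34 | 0.0022 | 0.34 | 0.0026 |
| 0.76 | 0.0042 | 0.76 | 0.0011 | 0.76 | 0.0057 |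
| 1.7 | 0.0179 | 1.7 | 0.0034 | 1.7 | 0.0206 |
| 3.8 | 0.1172 | 3.8 | 0.0151 | 3.8 | 0.1344 |

(scatter of a reading: 0.001 M)

- the power of [substrate] that the first rate follows, about the charge of the ash run; measure it at two percent of substrate made into target (one fixed amount of target, the same in the runs compared)
- the power of [partner] that the first rate follows, about the charge of the ash run; measure it at two percent of substrate made into target
- the maple run starts with 0.150 M less of substrate and of partner than the ash run, and with no target. Compared where both hold the same amount of substrate, once fifteen percent of what the maple run was charged with has turned into target, is the maple run faster, slower or alike (within a tenth)?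
- target in the alder run at 7.6 min, as a share of the substrate charged

- Overall: substrate + partner -> target, with catalyst as catalyst.
- Constant volume, constant temperature.
- Bound and free are read together.
- "The second partner" is partner.
- An order is taken over about fifteen percent of the charge, up and down.

1. I write rate = b([target] + s)[substrate]. This is autocatalysis on a small background, and s is the seed.

2. Integrating this rule, ln(([target] + s)/[substrate]) climbs in a straight line. With the seed left out, the last two ash readings give a growth constant of 1.16 min⁻¹, and the line traced back to zero time gives s = 0.00315 M.

3. Putting that back gives 1.10 min⁻¹, and so a seed of 0.00359 M, the amount of target that would run as fast as the background.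

4. Two times follow for this charge: the growth time 0.912 min and the background time 64.4 min. Their ratio is 70.6, so take-off comes at the growth time times its logarithm, 3.88 min.

5. The alder run has the ash charge, so I reckon 98.3%.

6. Divide the maple rate by the ash rate at equal substrate and time drops out. At 0.0150 M of target in the maple run and 0.165 M in the ash run, both hold 0.0850 M of substrate and 0.585 M of partner. The ratio is 0.110, so the maple run is slower.

7. The rule carries substrate order 1. The birch run has twice the partner and reads 1.15 times the ash target at 3.8 min. Per doubling that is a power of 0.198, but it compares accumulated target, not rates, and a curve that feeds on its own target widens a gap in rate, so I hold it as a rough mark for the partner order, likely high.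

The forecast gives 1 for substrate, 0.15 for partner, slower for the maple run and 98% (from 88% to 100%) for the alder run, holding that “the rate grows as target builds up”.

The flask gives 0.95, 0.17, slower with a rate ratio of 0.11, and 98.0%.

    catalyst + substrate ⇌ catalyst-substrate complex, settled at all times (1.320 M⁻¹)
    catalyst-substrate complex + partner → target + catalyst + by-product (44.16 M⁻¹ min⁻¹)
    substrate + partner + target → 2 target (71.40 M⁻² min⁻¹)
    substrate + partner ⇌ idle substrate-reagent adduct, settled at all times (15.10 M⁻¹)

The alder yield rests on one step. Take away the passing of substrate, partner and target into more target, and the alder run falls from 98.0% to 11.8%. That stripped flask has no growth, just the background, so my seed predicts its yield from the asked time over the background time: 11.1%. The simulated run without the step stands at 11.8%.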